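**Plan**
Retrosynthesis: the quinone C–N bond is cut first (isopentylamine for methoxide) and the hydroxyquinone is taken back to a 2,3,5,6‑tetramethoxyphenyl group. The decalin is then opened at C4–C5 and C9–C10 while the C9 methyl returns to C10 and the hydrogens on C8 and C10 return to C9 and C5; the aryl–C11 bond is cut last.
Forward: farnesyl bromide is joined to lithiated tetramethoxybenzene, one acid‑triggered cascade closes ring A, then ring B, and shifts the backbone, and oxidation, mono‑saponification and amine exchange finish the quinone.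
Enabling feature: the decalin (ring A = C1–C5/C10 with C4 gem‑dimethyl, ring B = C5–C10) is a cyclised farnesyl chain after three 1,2‑shifts. The methyl on C9 (missing from C10), the hydrogens on C8 and C10, and the C5=C6 olefin where the cation ended record this.
Stereochemistry: C8 (S), C9 (R) and C10 (S) all arise in the key step. The chiral acid fixes the absolute sense, the (E,E)‑chain in a chair–chair fold fixes the relative one, and antiperiplanar shifts pass it on.

Key step: step 2

Remark: sesquiterpene carbons carry drimane locants (C11 = benzylic CH2, C12 = methyl on C8; C3=C4 is the terminal olefin of the farnesyl chain), and the antipode of the confined acid that gives the 5S,10S fold is assumed to be the (S,S)‑form, to be confirmed in the first experiment.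

**Route**

Step 1
Reactants: 1 1,2,4,5‑tetramethoxybenzene; 2 (2E,6E)‑farnesyl bromide
Product: 4 1‑[(2E,6E)‑3,7,11‑trimethyldodeca‑2,6,10‑trien‑1‑yl]‑2,3,5,6‑tetramethoxybenzene, via tetramethoxyphenyllithium 3 (not isolated)
Conditions: n‑BuLi (1.0 equiv), TMEDA, THF, 0 °C; then CuBr·SMe2 (cat.), 2, −78 °C → rt
Reagents that add atoms: none
Why: Directed ortho‑lithiation between two methoxy groups followed by copper‑catalysed SN2 allylic substitution at the primary carbon should join the chain without SN2′ transposition and with the 2E olefin intact, one equivalent of base limiting metalation to one of the two equivalent C–H positions.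

Step 2
Reactants: 4 the (E,E)‑farnesyl tetramethoxybenzene
Product: 6 2,3,5,6‑tetramethoxy‑1‑{[(1R,2S,8aS)‑1,2,5,5‑tetramethyl‑1,2,3,5,6,7,8,8a‑octahydronaphthalen‑1‑yl]methyl}benzene (drimane locants 8S,9R,10S: 8β‑CH3, 9β‑CH3, 9α‑CH2Ar, 10α‑H, C5=C6), via drimanyl C8 cation 5 (not isolated)
Conditions: (S,S)‑IDPi (confined imidodiphosphorimidate Brønsted acid, 10 mol%), (CF3)3COH/CH2Cl2, −20 °C → rt, high dilution; Et3N quench
Reagents that add atoms: none
Why: Proposed new method: the confined acid protonates C3 of the terminal olefin and, with the (E,E)‑chain held in a chair–chair fold inside its pocket, the C4 cation is taken up by C5 and the C10 cation by C9 to give the trans‑fused ion pair 5, in which H9α, CH3‑10β and H5α are axial and antiperiplanar, so that H(C9→C8), CH3(C10→C9) and H(C5→C10) migrate suprafacially, each move bringing the charge back toward the anion left near C3/C4, until the C5 cation gives up H6 to that anion and the acid is regenerated. The closest known reaction types are the proton‑initiated enantioselective bicyclisation of (E,E)‑homofarnesyl substrates by chiral Brønsted acids (Lewis‑acid‑assisted BINOL acids, confined imidodiphosphorimidates in fluorinated alcohols) and the BF3·OEt2‑induced 1,2‑H/1,2‑CH3 (friedo) rearrangement of drimenyl arenes; their union in one operation and the stop at C5=C6 are untested. Ring A closes 6‑endo‑trig (bond C4–C5) and ring B 6‑endo‑trig (bond C9–C10), both as cation–olefin additions through chair transition states. The absolute configuration is set by the enantioface of C3=C4 that the chiral acid protonates in concert with the first closure, the relative configuration of 5 (5α‑H, 9α‑H, 10β‑CH3) by the E geometry of both internal olefins in the all‑chair fold, and each stereospecific anti shift passes it on to C8 (S, CH3 β), C9 (R, CH3 β, CH2Ar α) and C10 (S, H α). The step needs onward migration instead of capture or early proton loss and termination by loss of H6: both ortho positions of the arene carry OMe and the medium holds no nucleophile, so 5 cannot close by Friedel–Crafts reaction, drimenes formed by premature deprotonation are re‑protonated by the strong acid and fed back, the methyl shift is driven by release of the 1,3‑diaxial C4β‑CH3/C10‑CH3 strain, and the bulky weakly basic anion should take the exposed axial H6 before a C4 methyl migrates.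

Step 3
Reactants: 6 the rearranged decalin tetramethoxybenzene
Product: 7 2,5‑dimethoxy‑3‑{[(1R,2S,8aS)‑1,2,5,5‑tetramethyl‑1,2,3,5,6,7,8,8a‑octahydronaphthalen‑1‑yl]methyl}cyclohexa‑2,5‑diene‑1,4‑dione
Conditions: CAN (2.5 equiv), MeCN/H2O, 0 °C, short reaction time
Reagents that add atoms: water, O
Why: Ceric ammonium nitrate oxidative demethylation of a 1,4‑dimethoxyarene should give the p‑quinone, both para pairs of methoxy groups leading by symmetry to the same 2,5‑dimethoxy‑3‑alkylquinone, while the isolated trisubstituted olefin and the three stereocentres are not touched at 0 °C.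

Step 4
Reactants: 7 the 2,5‑dimethoxyquinone
Product: 8 2‑hydroxy‑5‑methoxy‑3‑{[(1R,2S,8aS)‑1,2,5,5‑tetramethyl‑1,2,3,5,6,7,8,8a‑octahydronaphthalen‑1‑yl]methyl}cyclohexa‑2,5‑diene‑1,4‑dione
Conditions: KOH, MeOH/H2O, 0 °C → rt; then 1 M HCl to pH 3, 0 °C
Reagents that add atoms: potassium hydroxide, [K+].[OH-]
Why: Addition–elimination saponification of a vinylogous ester should remove the methoxy group beside the side chain, which is twisted out of the quinone plane and is the poorer donor so that its carbon is the more electrophilic, and the hydroxyquinone anion formed resists a second attack.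

Step 5
Reactants: 8 the 2‑hydroxy‑5‑methoxyquinone; 9 3‑methylbutan‑1‑amine
Product: 10 nakijiquinone M, 2‑hydroxy‑5‑[(3‑methylbutyl)amino]‑3‑{[(1R,2S,8aS)‑1,2,5,5‑tetramethyl‑1,2,3,5,6,7,8,8a‑octahydronaphthalen‑1‑yl]methyl}cyclohexa‑2,5‑diene‑1,4‑dione
Conditions: 9 (3 equiv), EtOH, rt; dilute aqueous acid wash
Reagents that add atoms: none
Why: Addition–elimination of a primary amine at C5 should turn the remaining vinylogous ester into the vinylogous amide, the deprotonated 2‑hydroxy group being inert and no stereocentre being involved.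

**Compound list**
1 | 1,2,4,5‑tetramethoxybenzene | COc1cc(OC)c(OC)cc1OC | starting material
2 | (2E,6E)‑farnesyl bromide | CC(C)=CCC/C(C)=C/CC/C(C)=C/CBr | starting material
3 | 2,3,5,6‑tetramethoxyphenyllithium | [Li]c1c(OC)c(OC)cc(OC)c1OC | intermediate
4 | 1‑[(2E,6E)‑farnesyl]‑2,3,5,6‑tetramethoxybenzene | COc1cc(OC)c(OC)c(C/C=C(\C)CC/C=C(\C)CCC=C(C)C)c1OC | intermediate
5 | 11‑(2,3,5,6‑tetramethoxyphenyl)drim‑8‑yl cation (trans‑decalin, 5α‑H, 9α‑H, 10β‑CH3), ion pair with the catalyst anion | COc1cc(OC)c(OC)c(C[C@H]2[C+](C)CC[C@H]3C(C)(C)CCC[C@@]32C)c1OC | intermediate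
6 | 2,3,5,6‑tetramethoxy‑1‑{[(1R,2S,8aS)‑1,2,5,5‑tetramethyl‑1,2,3,5,6,7,8,8a‑octahydronaphthalen‑1‑yl]methyl}benzene | COc1cc(OC)c(OC)c(C[C@@]2(C)[C@@H]3CCCC(C)(C)C3=CC[C@@H]2C)c1OC | intermediate
7 | 2,5‑dimethoxy‑3‑{[(1R,2S,8aS)‑decalinyl]methyl}‑1,4‑benzoquinone | COC1=CC(=O)C(OC)=C(C[C@@]2(C)[C@@H]3CCCC(C)(C)C3=CC[C@@H]2C)C1=O | intermediate
8 | 2‑hydroxy‑5‑methoxy‑3‑{[(1R,2S,8aS)‑decalinyl]methyl}‑1,4‑benzoquinone | COC1=CC(=O)C(O)=C(C[C@@]2(C)[C@@H]3CCCC(C)(C)C3=CC[C@@H]2C)C1=O | intermediate
9 | 3‑methylbutan‑1‑amine | CC(C)CCN | starting material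
10 | nakijiquinone M | CC(C)CCNC1=CC(=O)C(O)=C(C[C@@]2(C)[C@@H]3CCCC(C)(C)C3=CC[C@@H]2C)C1=O | target

**Count**
Total steps: 5. Longest linear sequence: 5 steps (1 → 4 → 6 → 7 → 8 → 10).

**Steps most likely to fail**

Step 2 (proposed new method). Four things may go wrong:
- weak enantioface discrimination at the terminal olefin, since the far end of the substrate is a bulky arene and not a polar group;
- arrest of the cascade by proton loss at the drimene stage;
- termination at the wrong position, by loss of H5 or H10 or by onward migration of a C4 methyl;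
- demethylative capture of the cation by an ortho‑methoxy oxygen.

The fallback uses known chemistry and builds ring B by cycloaddition. It sets out from 1 (used as its lithio derivative 3) and returns to the route at 6; the decalin partner comes from commercial 2,2‑dimethylcyclohexanone. The ketone is converted with LDA and PhNTf2 into 6,6‑dimethylcyclohex‑1‑en‑1‑yl triflate F1. Stille coupling with tributyl(vinyl)stannane (Pd(PPh3)4, LiCl, THF) gives 6,6‑dimethyl‑1‑vinylcyclohex‑1‑ene F2. An exo‑selective Diels–Alder reaction of F2 with (E)‑2‑methylbut‑2‑enal, catalysed by a chiral oxazaborolidinium triflimide, should give (1R,2S,8aR)‑1,2,5,5‑tetramethyl‑1,2,3,5,6,7,8,8a‑octahydronaphthalene‑1‑carbaldehyde F3. The E‑dienophile places the C8 and C9 methyls cis, the exo formyl group ends up cis to H10, and the catalyst antipode selects the enantiomer. Addition of 3 to this non‑enolisable aldehyde gives the C11 carbinol F4 (either epimer). Its S‑methyl xanthate F5 (NaH, CS2, MeI) is reduced with Bu3SnH/AIBN (Barton–McCombie deoxygenation) to 6.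

Step 3. Oxidation across an ortho pair of methoxy groups, allylic oxidation, or migration of the C5=C6 bond under the nitric acid released may erode the yield. The fallback sets out from 6 and returns at 7 without cerium(IV) and without strong acid. Anodic oxidation of 6 in methanolic KOH (undivided cell, carbon anode) should give the quinone bis(dimethyl ketal) F6, the electron‑rich arene being oxidised well before the isolated olefin. Hydrolysis of the two ketals with aqueous acetic acid then gives 7.

Step 4. Hydroxide may attack the other vinylogous ester, or both may be hydrolysed. The fallback sets out from 7 and returns at 10, and avoids the need to tell the two methoxy groups apart. Both are hydrolysed (aqueous NaOH, EtOH, heat; then acid) to the 2,5‑dihydroxy‑3‑alkyl‑1,4‑benzoquinone F7. Condensation of F7 with 9 in warm EtOH should occur at the unhindered C5 beside the ring C–H and not at C2 beside the neopentyl‑type side chain. This is the known behaviour of 3‑alkyl‑2,5‑dihydroxybenzoquinones with primary amines and gives 10 directly.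

**Further compounds**
F1 | step 2 | 6,6‑dimethylcyclohex‑1‑en‑1‑yl trifluoromethanesulfonate | CC1(C)CCCC=C1OS(=O)(=O)C(F)(F)F
F2 | step 2 | 6,6‑dimethyl‑1‑vinylcyclohex‑1‑ene | C=CC1=CCCCC1(C)C
F3 | step 2 | (1R,2S,8aR)‑1,2,5,5‑tetramethyl‑1,2,3,5,6,7,8,8a‑octahydronaphthalene‑1‑carbaldehyde | O=C[C@@]1(C)[C@@H]2CCCC(C)(C)C2=CC[C@@H]1C
F4 | step 2 | (2,3,5,6‑tetramethoxyphenyl)[(1R,2S,8aR)‑1,2,5,5‑tetramethyl‑1,2,3,5,6,7,8,8a‑octahydronaphthalen‑1‑yl]methanol, either C11 epimer | COc1cc(OC)c(OC)c(C(O)[C@@]2(C)[C@@H]3CCCC(C)(C)C3=CC[C@@H]2C)c1OC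
F5 | step 2 | O‑[C11 carbinol of F4] S‑methyl dithiocarbonate (xanthate) | COc1cc(OC)c(OC)c(C(OC(=S)SC)[C@@]2(C)[C@@H]3CCCC(C)(C)C3=CC[C@@H]2C)c1OC
F6 | step 3 | 1,3,3,4,6,6‑hexamethoxy‑2‑{[(1R,2S,8aS)‑1,2,5,5‑tetramethyl‑1,2,3,5,6,7,8,8a‑octahydronaphthalen‑1‑yl]methyl}cyclohexa‑1,4‑diene (quinone bis(dimethyl ketal)) | COC1=C(C[C@@]2(C)[C@@H]3CCCC(C)(C)C3=CC[C@@H]2C)C(OC)(OC)C(OC)=CC1(OC)OC
F7 | step 4 | 2,5‑dihydroxy‑3‑{[(1R,2S,8aS)‑1,2,5,5‑tetramethyl‑1,2,3,5,6,7,8,8a‑octahydronaphthalen‑1‑yl]methyl}‑1,4‑benzoquinone | O=C1C=C(O)C(=O)C(C[C@@]2(C)[C@@H]3CCCC(C)(C)C3=CC[C@@H]2C)=C1O
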